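**Plan**

- Cuts, backward: the nine O-alkyl bonds first; then ring C (C1 = O–ring B, C2 = OH, C3 = H, C4 = OH, C5 = ring D, C6 = OH) is dismantled completely. C2–C3 and C4–C5 go to ethoxyacetylene; C1–C6 and a transient C2–C5 bond go to an aryloxyketene and an aryl ynol ether.
- Further cuts: the ring D–alkyne bond (Negishi), the ring A–O–ring B ether (Ullmann at an unhindered bromide) and the O–CH2 bond of an aryloxyacetate (SN2). Neither tetra-ortho-substituted link is ever made by joining two arenes.
- Forward order: rings A, B and D are bought; A–O–B is joined first; a four-membered ring unites the A/B fragment with the D fragment; ring C is grown last from that cyclobutenone by a two-carbon benzannulation; global dealkylation ends the route.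
- Enabling feature: ring C is a 1,2,3,5-tetraoxygenated benzene reading O-aryl, OH, H, OH, aryl, OH. The C2 oxygen is the ketene carbonyl oxygen, the two oxygens meta to it (C4, C6) are ynol ether oxygens, C1 is the ketene α-carbon and C5 the aryl-bearing alkyne carbon.
- Stereochemistry: the target has no stereocentre and the C–D axis is not stereogenic because ring D is symmetric. The one sp3 centre on the way (C4 of the cyclobutenone) is racemic and disappears on aromatisation.

Key step: step 7

Remark on the chemistry: ArO below stands for the 4-(3,5-dimethoxyphenoxy)-2,6-dimethoxyphenoxy group (rings A and B). Its ring A is the most nucleophilic site of every intermediate, which dictates the reagents of steps 3 and 4. Ethoxyacetylene is taken as its commercial hexane solution.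

**Route**

Step 1
Reactants: 1 4-bromo-2,6-dimethoxyphenol; 2 tert-butyl bromoacetate
Product: 3 tert-butyl 2-(4-bromo-2,6-dimethoxyphenoxy)acetate
Conditions: K2CO3, DMF, 50 °C
Reagents that add atoms: none
Why: Williamson ether synthesis, in which the phenoxide of 1, although flanked by two methoxy groups, is alkylated by SN2 at the unhindered primary carbon of the α-bromo ester, placing the future ring B–O–ring C oxygen on an sp3 carbon that later becomes C1 of ring C.

Step 2
Reactants: 3 tert-butyl 2-(4-bromo-2,6-dimethoxyphenoxy)acetate; 4 3,5-dimethoxyphenol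
Product: 5 tert-butyl 2-[4-(3,5-dimethoxyphenoxy)-2,6-dimethoxyphenoxy]acetate
Conditions: CuI (10 mol %), N,N-dimethylglycine (30 mol %), Cs2CO3, 1,4-dioxane, 90 °C, argon
Reagents that add atoms: none
Why: Ullmann diaryl ether coupling, which should work because the bromide of 3 has two free ortho positions, amino-acid-ligated copper couples such electron-rich bromides with phenols under carbonate conditions, and the tert-butyl ester resists attack by the phenoxide.

Step 3
Reactants: 5 tert-butyl 2-[4-(3,5-dimethoxyphenoxy)-2,6-dimethoxyphenoxy]acetate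
Product: 6 2-[4-(3,5-dimethoxyphenoxy)-2,6-dimethoxyphenoxy]acetic acid
Conditions: CF3CO2H/CH2Cl2 (1:4), Et3SiH (2.5 equiv), 0 °C to rt
Reagents that add atoms: none
Why: Acidolysis of the tert-butyl ester by alkyl–oxygen cleavage, with Et3SiH present to reduce the tert-butyl cation to isobutane before it can alkylate the 1,3,5-trioxygenated ring A in a Friedel–Crafts reaction.

Step 4
Reactants: 6 2-[4-(3,5-dimethoxyphenoxy)-2,6-dimethoxyphenoxy]acetic acid
Product: 7 2-[4-(3,5-dimethoxyphenoxy)-2,6-dimethoxyphenoxy]acetyl chloride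
Conditions: 1-chloro-N,N,2-trimethylprop-1-en-1-amine (1.1 equiv), CH2Cl2, 0 °C to rt; volatiles removed, crude used at once
Reagents that add atoms: 1-chloro-N,N,2-trimethylprop-1-en-1-amine, CC(C)=C(Cl)N(C)C
Why: Acid chloride formation with an α-chloroenamine under neutral conditions, chosen because oxalyl chloride or Vilsmeier-type chloroiminium species would acylate or formylate ring A, whereas here the only by-product is an inert tertiary amide.

Step 5
Reactants: 8 ethoxyacetylene; 9 2-iodo-1,3,5-trimethoxybenzene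
Product: 12 2-(ethoxyethynyl)-1,3,5-trimethoxybenzene, via lithium ethoxyacetylide 10 (not isolated), via ethoxyethynylzinc chloride 11 (not isolated)
Conditions: 8, n-BuLi, THF, −78 °C; ZnCl2, −78 to 0 °C; then 9, Pd(PPh3)4 (zerovalent palladium, 5 mol %), rt to 40 °C; NaHCO3 work-up, Et3N-deactivated silica
Reagents that add atoms: none
Why: Negishi coupling (oxidative addition of zerovalent palladium into the C–I bond, transmetalation with the alkynylzinc chloride, reductive elimination), in which the rod-shaped alkynyl group tolerates the two ortho methoxy groups and the mild temperature avoids retro-ene loss of ethylene from the ynol ether.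

Step 6
Reactants: 7 2-[4-(3,5-dimethoxyphenoxy)-2,6-dimethoxyphenoxy]acetyl chloride; 12 2-(ethoxyethynyl)-1,3,5-trimethoxybenzene
Product: 14 4-[4-(3,5-dimethoxyphenoxy)-2,6-dimethoxyphenoxy]-3-ethoxy-2-(2,4,6-trimethoxyphenyl)cyclobut-2-en-1-one (racemic), via aryloxyketene 13 (not isolated)
Conditions: Et3N (1.5 equiv), 12 (1.3 equiv), CH2Cl2, 0 °C to rt, 7 added slowly by syringe pump
Reagents that add atoms: none
Why: Ketene–alkyne [2+2] cycloaddition after dehydrochlorination of the acid chloride, in which the oxygen-free carbon of the ynol ether attacks the ketene carbonyl carbon and the resulting oxocarbenium–enolate closes, so that ring D ends next to the carbonyl and OEt at C3, while the new sp3 centre C4 (H and ArO) forms as a racemate under no stereocontrol, which is immaterial.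

Step 7
Reactants: 14 4-[4-(3,5-dimethoxyphenoxy)-2,6-dimethoxyphenoxy]-3-ethoxy-2-(2,4,6-trimethoxyphenyl)cyclobut-2-en-1-one (racemic); 8 ethoxyacetylene
Product: 19 2-[4-(3,5-dimethoxyphenoxy)-2,6-dimethoxyphenoxy]-3,5-diethoxy-4-(2,4,6-trimethoxyphenyl)phenol, via vinylketene 15 (not isolated), via 4-vinylcyclobutenone 16 (not isolated), via dienylketene 17 (not isolated), via cyclohexadienone 18 (not isolated)
Conditions: 8 (5 equiv), degassed toluene, sealed tube, 80 °C
Reagents that add atoms: none
Why: Danheiser benzannulation of a cyclobutenone with an alkoxyacetylene: heating opens 14 by conrotatory 4π electrocyclic cleavage of the C(=O)–CH(OAr) bond to vinylketene 15, the aryloxy donor on the sp3 carbon lowering the barrier and turning outward. The ketene C=C of 15 then undergoes a [2+2] cycloaddition with ethoxyacetylene in which the carbonyl carbon bonds to the alkyne CH carbon and the ring-D-bearing α-carbon bonds to the C(OEt) carbon, giving the four-membered ring of 16. A second 4π opening of 16 (cleavage of the C(=O)–C(ring D) bond) gives dienylketene 17, whose thermal disrotatory 6π electrocyclisation joins the ketene carbon to the aryloxy-bearing carbon and so closes six-membered ring C as dienone 18; tautomerisation gives phenol 19. No stereocentre survives, since the sp3 carbons of 14, 16 and 18 are racemic and all become aromatic carbons. The selectivity needed is regiochemical (H ortho and OEt meta to the new hydroxyl) and is secured by the polarisation of the ynol ether, whose oxygen-free terminus is the nucleophile toward the electrophilic ketene carbon; reversible closure of the ketenes should funnel the geometric isomers of 17 to the one that can cyclise.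

Step 8
Reactants: 19 2-[4-(3,5-dimethoxyphenoxy)-2,6-dimethoxyphenoxy]-3,5-diethoxy-4-(2,4,6-trimethoxyphenyl)phenol
Product: 20 3-[4-(3,5-dihydroxyphenoxy)-2,6-dihydroxyphenoxy]-[1,1'-biphenyl]-2,2',4,4',6,6'-hexol (CNP0308688.0)
Conditions: BBr3 (20 equiv), CH2Cl2, −78 °C to rt, argon; then H2O, 0 °C; reversed-phase purification under inert gas
Reagents that add atoms: none
Why: Lewis-acid ether cleavage with BBr3, in which each alkyl aryl ether oxygen is complexed and bromide attacks the methyl or ethyl carbon by SN2, whereas the two diaryl ether links and the biaryl bond offer no sp3 carbon and persist, and hydrolysis of the aryl borates releases the decaphenol.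

**Compound list**

1 | 4-bromo-2,6-dimethoxyphenol (ring B) | COc1cc(Br)cc(OC)c1O | starting material
2 | tert-butyl bromoacetate | CC(C)(C)OC(=O)CBr | starting material
3 | tert-butyl 2-(4-bromo-2,6-dimethoxyphenoxy)acetate | COc1cc(Br)cc(OC)c1OCC(=O)OC(C)(C)C | intermediate
4 | 3,5-dimethoxyphenol (ring A) | COc1cc(O)cc(OC)c1 | starting material
5 | tert-butyl 2-[4-(3,5-dimethoxyphenoxy)-2,6-dimethoxyphenoxy]acetate | COc1cc(Oc2cc(OC)c(OCC(=O)OC(C)(C)C)c(OC)c2)cc(OC)c1 | intermediate
6 | 2-[4-(3,5-dimethoxyphenoxy)-2,6-dimethoxyphenoxy]acetic acid | COc1cc(Oc2cc(OC)c(OCC(=O)O)c(OC)c2)cc(OC)c1 | intermediate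
7 | 2-[4-(3,5-dimethoxyphenoxy)-2,6-dimethoxyphenoxy]acetyl chloride | COc1cc(Oc2cc(OC)c(OCC(=O)Cl)c(OC)c2)cc(OC)c1 | intermediate
8 | ethoxyacetylene | CCOC#C | starting material
9 | 2-iodo-1,3,5-trimethoxybenzene (ring D) | COc1cc(OC)c(I)c(OC)c1 | starting material
10 | lithium ethoxyacetylide | CCOC#C[Li] | intermediate
11 | ethoxyethynylzinc chloride | CCOC#C[Zn]Cl | intermediate
12 | 2-(ethoxyethynyl)-1,3,5-trimethoxybenzene | CCOC#Cc1c(OC)cc(OC)cc1OC | intermediate
13 | aryloxyketene, 2-[4-(3,5-dimethoxyphenoxy)-2,6-dimethoxyphenoxy]ethen-1-one | O=C=COc1c(OC)cc(Oc2cc(OC)cc(OC)c2)cc1OC | intermediate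
14 | 4-[4-(3,5-dimethoxyphenoxy)-2,6-dimethoxyphenoxy]-3-ethoxy-2-(2,4,6-trimethoxyphenyl)cyclobut-2-en-1-one (racemic) | CCOC1=C(c2c(OC)cc(OC)cc2OC)C(=O)C1Oc1c(OC)cc(Oc2cc(OC)cc(OC)c2)cc1OC | intermediate
15 | vinylketene, (Z)-4-ArO-3-ethoxy-2-(2,4,6-trimethoxyphenyl)buta-1,3-dien-1-one (ArO cis to OEt) | O=C=C(c1c(OC)cc(OC)cc1OC)/C(OCC)=C/Oc1c(OC)cc(Oc2cc(OC)cc(OC)c2)cc1OC | intermediate
16 | 4-vinylcyclobutenone, 4-[(Z)-2-ArO-1-ethoxyethenyl]-3-ethoxy-4-(2,4,6-trimethoxyphenyl)cyclobut-2-en-1-one (racemic) | O=C1C=C(OCC)C1(c1c(OC)cc(OC)cc1OC)/C(OCC)=C/Oc1c(OC)cc(Oc2cc(OC)cc(OC)c2)cc1OC | intermediate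
17 | dienylketene, 6-ArO-3,5-diethoxy-4-(2,4,6-trimethoxyphenyl)hexa-1,3,5-trien-1-one (the two chain arms cis on the central double bond) | O=C=C/C(OCC)=C(c1c(OC)cc(OC)cc1OC)\C(OCC)=C\Oc1c(OC)cc(Oc2cc(OC)cc(OC)c2)cc1OC | intermediate
18 | cyclohexadienone, 6-ArO-3,5-diethoxy-4-(2,4,6-trimethoxyphenyl)cyclohexa-2,4-dien-1-one (racemic) | O=C1C=C(OCC)C(c2c(OC)cc(OC)cc2OC)=C(OCC)C1Oc1c(OC)cc(Oc2cc(OC)cc(OC)c2)cc1OC | intermediate
19 | 2-[4-(3,5-dimethoxyphenoxy)-2,6-dimethoxyphenoxy]-3,5-diethoxy-4-(2,4,6-trimethoxyphenyl)phenol | CCOc1cc(O)c(Oc2c(OC)cc(Oc3cc(OC)cc(OC)c3)cc2OC)c(OCC)c1-c1c(OC)cc(OC)cc1OC | intermediate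
20 | 3-[4-(3,5-dihydroxyphenoxy)-2,6-dihydroxyphenoxy]-[1,1'-biphenyl]-2,2',4,4',6,6'-hexol (CNP0308688.0) | Oc1cc(O)cc(Oc2cc(O)c(Oc3c(O)cc(O)c(-c4c(O)cc(O)cc4O)c3O)c(O)c2)c1 | target

**Count and risks**

Total step count: 8. Longest linear sequence: 7 steps (steps 1, 2, 3, 4, 6, 7, 8); step 5 is the convergent branch.

Most likely to fail, in order of risk:

1. Step 7. The [2+2] capture of vinylketene 15 has to create a quaternary carbon carrying the doubly ortho-methoxylated ring D. If that capture is slow, the ketene may dimerise or acylate the product phenol. In addition, ethoxyacetylene loses ethylene above about 100 °C, which narrows the temperature window for opening the donor-stabilised cyclobutenone. The fallback uses the two ynol ethers in the opposite order; it sets out from 7 and 8 and returns to the route at 20. Acid chloride 7 is dehydrochlorinated with Et3N in the presence of excess 8 to give 4-[4-(3,5-dimethoxyphenoxy)-2,6-dimethoxyphenoxy]-3-ethoxycyclobut-2-en-1-one F1, an unhindered ketene–ethoxyacetylene [2+2]. F1 is then heated with aryl ynol ether 12 (toluene, 80 °C) in the same benzannulation manifold. Ring D now enters on an sp carbon and never sits on a quaternary centre. The product should be the isomeric monophenol 2-[4-(3,5-dimethoxyphenoxy)-2,6-dimethoxyphenoxy]-3,5-diethoxy-6-(2,4,6-trimethoxyphenyl)phenol F2, with its hydroxyl between the O–ring B carbon and the ring D carbon. BBr3 under the conditions of step 8 converts F2 into 20, since F2 and 19 differ only in which of the three ring C oxygens is free.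

2. Step 6. Dimerisation of the short-lived aryloxyketene may outrun its cycloaddition to the hindered aryl ynol ether, and the ammonium salt may hydrate the acid-sensitive ynol ether. The fallback replaces the ketene by a non-dimerising, more electrophilic keteniminium ion; it sets out from 7 and returns at 14. Acid chloride 7 and pyrrolidine give 2-[4-(3,5-dimethoxyphenoxy)-2,6-dimethoxyphenoxy]-1-(pyrrolidin-1-yl)ethan-1-one F3. Activation with Tf2O and 2,4,6-trimethylpyridine (CH2Cl2, −78 to 0 °C) gives the keteniminium salt 1-{2-[4-(3,5-dimethoxyphenoxy)-2,6-dimethoxyphenoxy]ethenylidene}pyrrolidin-1-ium triflate F4. Its [2+2] cycloaddition with 12 follows the same polarity as the ketene and should give 1-{4-[4-(3,5-dimethoxyphenoxy)-2,6-dimethoxyphenoxy]-3-ethoxy-2-(2,4,6-trimethoxyphenyl)cyclobut-2-en-1-ylidene}pyrrolidin-1-ium triflate F5 (racemic). Hydrolysis of the iminium carbon with water returns 14.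

3. Step 5. Oxidative addition and transmetalation at the electron-rich, doubly ortho-substituted iodide may be slow enough for alkynylzinc homocoupling or protodeiodination to take over, and the aryl ynol ether may be lost by hydration or ethylene extrusion during isolation. The fallback builds the triple bond by elimination instead of cross-coupling; it sets out from 9 and returns at 12. Iodine–lithium exchange of 9 (n-BuLi, THF, −78 °C) gives 2,4,6-trimethoxyphenyllithium F6. Acylation with 2-ethoxy-N-methoxy-N-methylacetamide (Weinreb ketone synthesis) gives 2-ethoxy-1-(2,4,6-trimethoxyphenyl)ethan-1-one F7. Enolisation with LiN(SiMe3)2 and trapping with PhNTf2 gives (Z)-2-ethoxy-1-(2,4,6-trimethoxyphenyl)ethenyl trifluoromethanesulfonate F8. Anti elimination of triflate with KOt-Bu (THF, −78 °C) gives 12 under basic, cold conditions.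

**Further compounds**

F1 | step 7 | 4-[4-(3,5-dimethoxyphenoxy)-2,6-dimethoxyphenoxy]-3-ethoxycyclobut-2-en-1-one (racemic) | CCOC1=CC(=O)C1Oc1c(OC)cc(Oc2cc(OC)cc(OC)c2)cc1OC
F2 | step 7 | 2-[4-(3,5-dimethoxyphenoxy)-2,6-dimethoxyphenoxy]-3,5-diethoxy-6-(2,4,6-trimethoxyphenyl)phenol | CCOc1cc(OCC)c(-c2c(OC)cc(OC)cc2OC)c(O)c1Oc1c(OC)cc(Oc2cc(OC)cc(OC)c2)cc1OC
F3 | step 6 | 2-[4-(3,5-dimethoxyphenoxy)-2,6-dimethoxyphenoxy]-1-(pyrrolidin-1-yl)ethan-1-one | COc1cc(Oc2cc(OC)c(OCC(=O)N3CCCC3)c(OC)c2)cc(OC)c1
F4 | step 6 | 1-{2-[4-(3,5-dimethoxyphenoxy)-2,6-dimethoxyphenoxy]ethenylidene}pyrrolidin-1-ium triflate | COc1cc(Oc2cc(OC)c(OC=C=[N+]3CCCC3)c(OC)c2)cc(OC)c1.[O-]S(=O)(=O)C(F)(F)F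
F5 | step 6 | 1-{4-[4-(3,5-dimethoxyphenoxy)-2,6-dimethoxyphenoxy]-3-ethoxy-2-(2,4,6-trimethoxyphenyl)cyclobut-2-en-1-ylidene}pyrrolidin-1-ium triflate (racemic) | CCOC1=C(c2c(OC)cc(OC)cc2OC)C(=[N+]2CCCC2)C1Oc1c(OC)cc(Oc2cc(OC)cc(OC)c2)cc1OC.[O-]S(=O)(=O)C(F)(F)F
F6 | step 5 | 2,4,6-trimethoxyphenyllithium | COc1cc(OC)c([Li])c(OC)c1
F7 | step 5 | 2-ethoxy-1-(2,4,6-trimethoxyphenyl)ethan-1-one | CCOCC(=O)c1c(OC)cc(OC)cc1OC
F8 | step 5 | (Z)-2-ethoxy-1-(2,4,6-trimethoxyphenyl)ethenyl trifluoromethanesulfonate | CCO/C=C(\OS(=O)(=O)C(F)(F)F)c1c(OC)cc(OC)cc1OC
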